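**Retrosynthetic overview**
1. Crotobarin 23 ⇐ α-methylenation at C16 and O-acetylation at C14 of the tetracyclic ketol lactone 21.
2. 21 ⇐ one-pot triple ring closure of the monocyclic enal–enone ester 17: a Michael addition (C16–C12) closes a cyclohexenone ring, then an oxa-Michael (O–C9)/aldol (C8–C14) domino closes the δ-lactone and the bicyclo[2.2.2]octane together.
3. 17 ⇐ cross-metathesis of allyl enone 15 ⇐ oxidative 1,3-transposition of tertiary allylic alcohol 14 ⇐ allyl addition to ethylidene ketone 12 ⇐ keto ester 8.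
4. 8 (ring B carrying C5 and quaternary C10) ⇐ imine Michael addition of ketone 3 to tert-butyl acrylate ⇐ catalytic asymmetric conjugate addition of isopropenyl Grignard to 2-methylcyclohexenone.
5. Ring order: ring B first; then the cyclohexenone ring; then lactone and bicyclo[2.2.2]octane in the same flask.

Assumption: atisane numbering is used (C5 = CH–isopropenyl, C10 = C–CH3, C9 = lactone C–O, C8/C12 = bridgeheads, C14 = CH–OAc, C15 = ketone, C16/C17 = exo-methylene, C1–C3 = propanoate arm), and the hand of the chiral ligand in step 1 is taken as the one that gives the (3R) ketone.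

**Step 1**
Reactants: 1 2-methylcyclohex-2-en-1-one; 2 isopropenylmagnesium bromide
Product: 3 (3R)-2-methyl-3-(prop-1-en-2-yl)cyclohexan-1-one (C-2 epimers)
Conditions: 2 (1.3 equiv), Cu(OTf)2 (4 mol %), chiral hydroxyalkyl-imidazolinium NHC precursor (5 mol %), Et2O, −30 °C; then H2O
Reagents that add atoms: 2 isopropenylmagnesium bromide, CC(=C)[Mg]Br
Why: Copper–NHC-catalysed asymmetric conjugate addition of a Grignard reagent to an α-substituted cyclic enone; the chiral copper complex delivers isopropenyl to one face of C3 (later C5), and the C2 epimer ratio is irrelevant because C2 is re-enolised in step 2.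

**Step 2**
Reactants: 3 (3R)-2-methyl-3-(prop-1-en-2-yl)cyclohexan-1-one; 4 benzylamine; 5 tert-butyl acrylate
Product: 8 tert-butyl 3-[(1S,6S)-1-methyl-2-oxo-6-(prop-1-en-2-yl)cyclohexyl]propanoate, via ketone N-benzyl imine 6 (not isolated), via keto ester N-benzyl imine 7 (not isolated)
Conditions: 4 (1.1 equiv), TsOH (1 mol %), toluene, reflux (Dean–Stark); 5 (2 equiv), THF, 60 °C; 20% aq. AcOH, 23 °C
Reagents that add atoms: 5 tert-butyl acrylate, C=CC(=O)OC(C)(C)C
Why: d'Angelo-type imine Michael addition: the more substituted secondary-enamine tautomer of 6 adds to the acrylate (aza-ene-like transition state) only at the methyl-bearing carbon and anti to the neighbouring isopropenyl group, which sets quaternary C10 with methyl cis and the propanoate arm trans to isopropenyl.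

**Step 3**
Reactants: 8 tert-butyl 3-[(1S,6S)-1-methyl-2-oxo-6-(prop-1-en-2-yl)cyclohexyl]propanoate; 9 acetaldehyde
Product: 12 tert-butyl 3-[(1S,3E,6S)-3-ethylidene-1-methyl-2-oxo-6-(prop-1-en-2-yl)cyclohexyl]propanoate, via lithium aldolate 10 (not isolated), via aldol mesylate 11 (not isolated)
Conditions: lithium diisopropylamide (1.05 equiv), THF, −78 °C; 9 (1.5 equiv); MsCl, −78→0 °C; DBU, 23 °C
Reagents that add atoms: 9 acetaldehyde, CC=O
Why: Directed aldol addition of the kinetic lithium enolate (the ring CH2 is the only enolisable ketone α-position), then mesylation and E1cB elimination to the conjugated (E)-ethylidene ketone; no new stereocentre survives.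

**Step 4**
Reactants: 12 tert-butyl 3-[(1S,3E,6S)-3-ethylidene-1-methyl-2-oxo-6-(prop-1-en-2-yl)cyclohexyl]propanoate; 13 allylmagnesium bromide
Product: 14 tert-butyl 3-[(1S,3E,6S)-3-ethylidene-2-hydroxy-1-methyl-2-(prop-2-en-1-yl)-6-(prop-1-en-2-yl)cyclohexyl]propanoate (both C-2 epimers)
Conditions: 13 (1.3 equiv), THF, −78 °C; then H2O
Reagents that add atoms: 13 allylmagnesium bromide, C=CC[Mg]Br
Why: Carbonyl 1,2-addition of an allyl Grignard reagent (six-membered SE2′ transition state), fast at the hindered enone carbonyl and faster than attack on the tert-butyl ester at −78 °C; the carbinol configuration is irrelevant because this carbon becomes sp2 in step 5.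

**Step 5**
Reactants: 14 tert-butyl 3-[(1S,3E,6S)-3-ethylidene-2-hydroxy-1-methyl-2-(prop-2-en-1-yl)-6-(prop-1-en-2-yl)cyclohexyl]propanoate
Product: 15 tert-butyl 3-[(1S,6S)-3-acetyl-1-methyl-2-(prop-2-en-1-yl)-6-(prop-1-en-2-yl)cyclohex-2-en-1-yl]propanoate
Conditions: pyridinium chlorochromate [C5H5NH][CrO3Cl] (2.5 equiv), 4 Å molecular sieves, CH2Cl2, 23 °C
Reagents that add atoms: pyridinium chlorochromate, [O-][Cr](=O)(=O)Cl.c1cc[nH+]cc1 (its oxo oxygen becomes the ketone O; the C9 hydroxyl O leaves on chromium)
Why: Babler–Dauben oxidative 1,3-transposition: the tertiary allylic chromate ester undergoes a [3,3] shift to the exocyclic secondary chromate, which is oxidised to the methyl ketone, giving the tetrasubstituted enone with acetyl on C8 and allyl on C9; no stereocentre is involved.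

**Step 6**
Reactants: 15 tert-butyl 3-[(1S,6S)-3-acetyl-1-methyl-2-(prop-2-en-1-yl)-6-(prop-1-en-2-yl)cyclohex-2-en-1-yl]propanoate; 16 (E)-crotonaldehyde
Product: 17 tert-butyl 3-[(1S,6S)-3-acetyl-1-methyl-2-[(2E)-4-oxobut-2-en-1-yl]-6-(prop-1-en-2-yl)cyclohex-2-en-1-yl]propanoate
Conditions: second-generation Hoveyda–Grubbs catalyst (5 mol %), 16 (6 equiv), CH2Cl2, 40 °C
Reagents that add atoms: 16 (E)-crotonaldehyde, C/C=C/C=O
Why: Olefin cross-metathesis of the monosubstituted allyl alkene with excess crotonaldehyde gives the (E)-enal; the isopropenyl group and the tetrasubstituted enone are unreactive, and ring-closing onto isopropenyl would need a bridgehead alkene.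

**Step 7**
Reactants: 17 tert-butyl 3-[(1S,6S)-3-acetyl-1-methyl-2-[(2E)-4-oxobut-2-en-1-yl]-6-(prop-1-en-2-yl)cyclohex-2-en-1-yl]propanoate
Product: 21 14-O-deacetyl-16-demethylenecrotobarin (tetracyclic ketol lactone), via octalone aldehyde ester 18 (not isolated), via octalone aldehyde acid 19 (not isolated), via lactone keto aldehyde 20 (not isolated)
Conditions: pyrrolidine (0.3 equiv), AcOH (0.3 equiv), CHCl3, 40 °C; then CF3CO2H–CH2Cl2 (1:3), 0→23 °C
Reagents that add atoms: none
Why: Proposed new method: the acetyl group, as its cross-conjugated dienamine, adds in an intramolecular 6-exo Michael reaction to the iminium-activated enal (closest known type: secondary-amine-catalysed intramolecular ketone-to-enal Michael additions), with C12 entering anti to the pseudo-axial C10 methyl and the CH2CHO arm equatorial; CF3CO2H then frees the acid and drives an oxa-Michael/aldol domino (closest known types: oxa-Michael/aldol annulations and the acid-mediated aldol closure of 3-oxocyclohexylacetaldehydes to 6-hydroxybicyclo[2.2.2]octan-2-ones) in which the carboxyl adds axially to C9 anti to the C10 methyl and the C8 enol attacks the aldehyde from the opposite face (trans-diaxial addition across C8=C9), so C8, C9 and C12 are fixed by the ring B chair and the tethers, C14–OH settles by reversible aldol on the ketone side (hydrogen-bonded, away from C10), and the now quaternary C8 blocks β-elimination of the lactone.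

**Step 8**
Reactants: 21 14-O-deacetyl-16-demethylenecrotobarin
Product: 22 16-demethylenecrotobarin (14-acetate)
Conditions: Ac2O (3 equiv), DMAP (10 mol %), pyridine, CH2Cl2, 0→23 °C
Reagents that add atoms: acetic anhydride, CC(=O)OC(C)=O
Why: DMAP-catalysed acetylation of the only hydroxyl, which points away from C10; capping the oxygen next to quaternary C8 shuts off retro-aldol and locks C14.

**Step 9**
Reactants: 22 16-demethylenecrotobarin
Product: 23 crotobarin
Conditions: (CH2O)n (5 equiv), i-Pr2NH·CF3CO2H (1.5 equiv), THF, 65 °C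
Reagents that add atoms: paraformaldehyde (as formaldehyde), C=O
Why: Mannich-type α-methylenation (ammonium-salt-promoted condensation with formaldehyde, then β-elimination): C16 is the only enolisable position of the C15 ketone and the bridgehead forbids an endocyclic isomer, so only the exo-methylene enone forms; no stereocentre changes.

**Compound list**
1 | 2-methylcyclohex-2-en-1-one | CC1=CCCCC1=O | starting material
2 | isopropenylmagnesium bromide | CC(=C)[Mg]Br | starting material
3 | (3R)-2-methyl-3-(prop-1-en-2-yl)cyclohexan-1-one (C-2 epimers) | CC1[C@H](C(C)=C)CCCC1=O | intermediate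
4 | benzylamine | NCc1ccccc1 | starting material
5 | tert-butyl acrylate | C=CC(=O)OC(C)(C)C | starting material
6 | N-benzyl imine of 3 (not isolated) | CC1[C@H](C(C)=C)CCCC1=NCc1ccccc1 | intermediate
7 | N-benzyl imine of 8 (not isolated) | C1(=NCc2ccccc2)CCC[C@@H](C(C)=C)[C@]1(C)CCC(=O)OC(C)(C)C | intermediate
8 | tert-butyl 3-[(1S,6S)-1-methyl-2-oxo-6-(prop-1-en-2-yl)cyclohexyl]propanoate | O=C1CCC[C@@H](C(C)=C)[C@]1(C)CCC(=O)OC(C)(C)C | intermediate
9 | acetaldehyde | CC=O | starting material
10 | lithium aldolate of 8 with acetaldehyde (3-(1-oxidoethyl) ketone, new centres mixed; not isolated) | [Li+].CC([O-])C1CC[C@@H](C(C)=C)[C@](C)(CCC(=O)OC(C)(C)C)C1=O | intermediate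
11 | methanesulfonate of the aldol (not isolated) | CC(OS(C)(=O)=O)C1CC[C@@H](C(C)=C)[C@](C)(CCC(=O)OC(C)(C)C)C1=O | intermediate
12 | tert-butyl 3-[(1S,3E,6S)-3-ethylidene-1-methyl-2-oxo-6-(prop-1-en-2-yl)cyclohexyl]propanoate | O=C1/C(=C/C)CC[C@@H](C(C)=C)[C@]1(C)CCC(=O)OC(C)(C)C | intermediate
13 | allylmagnesium bromide | C=CC[Mg]Br | starting material
14 | tert-butyl 3-[(1S,3E,6S)-3-ethylidene-2-hydroxy-1-methyl-2-(prop-2-en-1-yl)-6-(prop-1-en-2-yl)cyclohexyl]propanoate (C-2 epimers) | OC1(CC=C)/C(=C/C)CC[C@@H](C(C)=C)[C@]1(C)CCC(=O)OC(C)(C)C | intermediate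
15 | tert-butyl 3-[(1S,6S)-3-acetyl-1-methyl-2-(prop-2-en-1-yl)-6-(prop-1-en-2-yl)cyclohex-2-en-1-yl]propanoate | C=CCC1=C(C(C)=O)CC[C@@H](C(C)=C)[C@]1(C)CCC(=O)OC(C)(C)C | intermediate
16 | (E)-crotonaldehyde | C/C=C/C=O | starting material
17 | tert-butyl 3-[(1S,6S)-3-acetyl-1-methyl-2-[(2E)-4-oxobut-2-en-1-yl]-6-(prop-1-en-2-yl)cyclohex-2-en-1-yl]propanoate | O=C/C=C/CC1=C(C(C)=O)CC[C@@H](C(C)=C)[C@]1(C)CCC(=O)OC(C)(C)C | intermediate
18 | tert-butyl 3-[(1S,2S,7S)-1-methyl-5-oxo-7-(2-oxoethyl)-2-(prop-1-en-2-yl)-1,2,3,4,5,6,7,8-octahydronaphthalen-1-yl]propanoate (not isolated) | C1C(=O)C2CC[C@@H](C(=C)C)[C@](C)(CCC(=O)OC(C)(C)C)C=2C[C@H]1CC=O | intermediate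
19 | 3-[(1S,2S,7S)-1-methyl-5-oxo-7-(2-oxoethyl)-2-(prop-1-en-2-yl)-1,2,3,4,5,6,7,8-octahydronaphthalen-1-yl]propanoic acid (not isolated) | C1C(=O)C2CC[C@@H](C(=C)C)[C@](C)(CCC(=O)O)C=2C[C@H]1CC=O | intermediate
20 | δ-lactone keto aldehyde, the 8,14-seco form of 21 (lactone O axial on C9, C8–H, C12–CH2CHO; not isolated) | C1C(=O)C2CC[C@@H](C(=C)C)[C@]3(C)CCC(=O)O[C@@]32C[C@H]1CC=O | intermediate
21 | 14-O-deacetyl-16-demethylenecrotobarin (5S,8S,9S,10S,12R,14S; C15 ketone, C14 OH on the ketone side, δ-lactone O on C9) | C1C(=O)[C@]23CC[C@@H](C(=C)C)[C@]4(C)CCC(=O)O[C@@]42C[C@H]1C[C@@H]3O | intermediate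
22 | 16-demethylenecrotobarin (14-acetate of 21) | C1C(=O)[C@]23CC[C@@H](C(=C)C)[C@]4(C)CCC(=O)O[C@@]42C[C@H]1C[C@@H]3OC(C)=O | intermediate
23 | crotobarin (5S,8S,9S,10S,12R,14S) | C=C1C(=O)[C@]23CC[C@@H](C(=C)C)[C@]4(C)CCC(=O)O[C@@]42C[C@H]1C[C@@H]3OC(C)=O | target

**Step count and risks**
Total step count: 9. Longest linear sequence: 9 steps (from 1).

Steps most likely to fail:

Step 7 (triple ring closure). The Michael step may give a poor C12 ratio, the oxa-Michael/aldol equilibrium may be shallow, or CF3CO2H may attack the isopropenyl group. The fallback sets out from 18 (isolated after the amine stage) and returns at 22. Heating 18 with pyrrolidine (1 equiv, toluene, 60 °C) lets the linear dienamine close the C8–C14 bond by α-selective (deconjugative) aldol addition. Capping in the same flask with Ac2O/pyridine gives the bicyclo[2.2.2]octenone acetate tert-butyl ester F4, which keeps a C9=C11 alkene. Iodolactonisation (I2, MeCN, 0 °C; the ester carbonyl attacks C9 and loses isobutene) gives the 11-iodo lactone acetate F5. Radical deiodination (Bu3SnH, AIBN, benzene, 80 °C) then gives 22. Here the lactone comes from halolactonisation onto the bicyclic alkene, not from conjugate addition.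

Step 1 (asymmetric conjugate addition). An α-branched alkenyl Grignard on an α-methyl enone may give low ee or conversion. The fallback sets out from 1 and returns at 3. Racemic addition of 2 (CuBr·SMe2 10 mol %, THF, −40 °C; H2O) gives the racemic ketone F1. Enzymatic kinetic resolution with a screened ketoreductase (NADPH, i-PrOH) reduces only the (3S) enantiomer to the alcohol F2. Unreduced (3R)-3 is separated by chromatography and rejoins the route.

Step 2 (quaternary centre by imine Michael addition). The crowded enamine may react slowly or at the wrong α-carbon. The fallback sets out from 3 and returns at 8. Thermodynamic silylation (Me3SiCl, NaI, Et3N, MeCN) gives the tetrasubstituted trimethylsilyl enol ether F3. MeLi (THF, 0 °C) unmasks the regiodefined lithium enolate, which adds to 5 at −78 °C anti to the isopropenyl group to give 8.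

**Further compounds**
F1 | step 1 | racemic 2-methyl-3-(prop-1-en-2-yl)cyclohexan-1-one | CC1C(C(C)=C)CCCC1=O
F2 | step 1 | 2-methyl-3-(prop-1-en-2-yl)cyclohexan-1-ol from the (3S) ketone | CC1C(O)CCC[C@@H]1C(C)=C
F3 | step 2 | trimethyl{[(3S)-2-methyl-3-(prop-1-en-2-yl)cyclohex-1-en-1-yl]oxy}silane (tetrasubstituted silyl enol ether of 3) | CC1=C(O[Si](C)(C)C)CCC[C@H]1C(C)=C
F4 | step 7 | bicyclo[2.2.2]octenone acetate tert-butyl ester (C9=C11 alkene, C14 OAc, C15 ketone, open propanoate arm) | C1C(=O)[C@]23CC[C@@H](C(=C)C)[C@](C)(CCC(=O)OC(C)(C)C)C2=C[C@H]1C[C@@H]3OC(C)=O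
F5 | step 7 | 11-iodo derivative of 22 (iodolactone acetate) | C1C(=O)[C@]23CC[C@@H](C(=C)C)[C@]4(C)CCC(=O)O[C@@]42C(I)[C@H]1C[C@@H]3OC(C)=O
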